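**Plan**
1. Retrosynthetic cuts, in order: the C5–C6 bond between the two carbinol carbons of the cyclohexene ring (to a dialdehyde); the γ-pyrone ring of the tetrahydrochromone (C4a–C4 and O1–C2, to a β-keto thioester and an ynoyl chloride); the C8–O aryl ether (to methyl L-threonate acetonide and the phenolic chromone); the chromone ring of the phenol.
2. Forward order: the aromatic chromone first, then the ether union, a two-carbon homologation, annulation of the second γ-pyrone ring, and last the carbocycle by reductive aldehyde–aldehyde (pinacol) coupling.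
3. Enabling feature: C5 hangs on C4a of the γ-pyrone ring and C6 on the C7–C8 chain at C8a, and both carry hydroxyls of a trans-diol. A pyranone-3-carbaldehyde and an α-silyloxy aldehyde can therefore be joined in one reductive step that closes the six-membered ring and sets both centres.
4. Stereochemistry: C7 comes from L-threonic acid (vitamin C chiral pool); C8 by SN2 inversion of the threonate α-carbinol; C6 and C5 arise in the pinacol step, C6 under control of C7 and C5 trans to C6 by the reagent.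
5. Helpers: the carbothioate is the masked C5 aldehyde (set free by Fukuyama reduction); the triethylsilyl ether on O7 is removed at the end.

Key step: step 13

Remark: the tetrahydrochromone unit is numbered O1, C2, C3, C4, C4a, C5, C6, C7, C8, C8a, and these labels are also used for the corresponding atoms of open-chain intermediates. The target SMILES is read as (5S,6R,7S,8S), that is 5,6-trans, 6,7-trans, 7,8-cis. Ar = 7-methoxy-4-oxo-2-(2-phenylethyl)-4H-chromen-6-yl.

**Route**

Step 1
Reactants: 1 2-methoxybenzene-1,4-diol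
Product: 2 1-(2,5-dihydroxy-4-methoxyphenyl)ethanone
Conditions: AcOH, BF3·OEt2, 90 °C; aqueous work-up
Reagents that add atoms: acetic acid, CC(=O)O
Why: BF3-promoted Friedel–Crafts acetylation (Fries-type) should occur at the ring carbon para to the methoxy group and ortho to a hydroxyl, the most activated free position, giving a chelated ortho-hydroxy ketone.

Step 2
Reactants: 2 1-(2,5-dihydroxy-4-methoxyphenyl)ethanone; 3 3-phenylpropanoyl chloride
Product: 5 6-hydroxy-7-methoxy-2-(2-phenylethyl)-4H-chromen-4-one, via aryl 1,3-diketone 4 (not isolated)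
Conditions: LiN(SiMe3)2 (4.2 equiv), THF, −78 to −10 °C; 3, −78 °C to rt; then AcOH, H2SO4 (cat.), 95 °C
Reagents that add atoms: none
Why: Baker–Venkataraman-type one-pot chromone synthesis: the lithium polyanion of 2 is C-acylated at the enolate carbon to give 4, and acid closes the pyranone by cyclodehydration through the 2'-hydroxyl, leaving the 5'-hydroxyl as the free 6-OH.

Step 3
Reactants: 6 but-3-yn-1-ylbenzene
Product: 7 5-phenylpent-2-ynoic acid
Conditions: n-BuLi, THF, −78 °C; CO2; aq. HCl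
Reagents that add atoms: carbon dioxide, O=C=O
Why: Carboxylation of the lithium acetylide formed by deprotonation of the terminal alkyne.

Step 4
Reactants: 7 5-phenylpent-2-ynoic acid
Product: 8 5-phenylpent-2-ynoyl chloride
Conditions: (COCl)2, DMF (cat.), CH2Cl2, 0 °C to rt; used crude
Reagents that add atoms: oxalyl chloride, ClC(=O)C(=O)Cl
Why: Acid chloride formation through Vilsmeier-type chloroiminium activation; the ynoyl chloride is used at once.

Step 5
Reactants: 9 methyl 3,4-O-isopropylidene-L-threonate [methyl (2R)-2-[(4S)-2,2-dimethyl-1,3-dioxolan-4-yl]-2-hydroxyacetate]; 5 6-hydroxy-7-methoxy-2-(2-phenylethyl)-4H-chromen-4-one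
Product: 10 methyl (2S)-2-(ArO)-2-[(4S)-2,2-dimethyl-1,3-dioxolan-4-yl]acetate
Conditions: PPh3, DIAD, THF, 0 °C to rt
Reagents that add atoms: none
Why: Mitsunobu etherification: the alkoxyphosphonium of the α-hydroxy ester is displaced by the phenoxide of 5 in an SN2 step, so C8 is inverted (threo to erythro) while C7 in the dioxolane is untouched.

Step 6
Reactants: 10 methyl (2S)-2-(ArO)-2-[(4S)-2,2-dimethyl-1,3-dioxolan-4-yl]acetate
Product: 11 (2S)-2-(ArO)-2-[(4S)-2,2-dimethyl-1,3-dioxolan-4-yl]acetic acid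
Conditions: LiOH, THF/H2O, 0 °C; aq. HCl to pH 3
Reagents that add atoms: lithium hydroxide, [Li+].[OH-]
Why: Saponification (acyl substitution by hydroxide) at 0 °C, where the chromone ring and the acetonide should survive and the α-aryloxy centre is not enolised.

Step 7
Reactants: 11 (2S)-2-(ArO)-2-[(4S)-2,2-dimethyl-1,3-dioxolan-4-yl]acetic acid
Product: 13 S-ethyl (4S)-4-(ArO)-4-[(4S)-2,2-dimethyl-1,3-dioxolan-4-yl]-3-oxobutanethioate, via acyl Meldrum's acid 12 (not isolated)
Conditions: Meldrum's acid, EDC·HCl, DMAP, CH2Cl2, 0 °C to rt; then EtSH, toluene, 80 °C (sealed)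
Reagents that add atoms: Meldrum's acid, CC1(C)OC(=O)CC(=O)O1; ethanethiol, CCS
Why: Meldrum's acid homologation (carbodiimide C-acylation, then thermal loss of acetone and CO2 from 12 with capture by the thiol) gives the β-keto thioester under neutral conditions that should not enolise C8.

Step 8
Reactants: 13 S-ethyl (4S)-4-(ArO)-4-[(4S)-2,2-dimethyl-1,3-dioxolan-4-yl]-3-oxobutanethioate; 8 5-phenylpent-2-ynoyl chloride
Product: 15 S-ethyl 2-[(S)-(ArO)[(4S)-2,2-dimethyl-1,3-dioxolan-4-yl]methyl]-4-oxo-6-(2-phenylethyl)-4H-pyran-3-carbothioate, via alkynoyl triketone 14 (not isolated)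
Conditions: MgCl2, pyridine, CH2Cl2, 0 °C to rt; then crude 14, Et3N, CH2Cl2, rt
Reagents that add atoms: none
Why: Magnesium-enolate C-acylation (soft enolisation) at the doubly activated methylene gives 14, whose ketone enol oxygen adds 6-endo-dig to the ynone β-carbon (oxa-Michael), which fixes the carbothioate on the pyranone carbon next to the side chain.

Step 9
Reactants: 15 S-ethyl 2-[(S)-(ArO)[(4S)-2,2-dimethyl-1,3-dioxolan-4-yl]methyl]-4-oxo-6-(2-phenylethyl)-4H-pyran-3-carbothioate
Product: 16 S-ethyl 2-[(1S,2S)-1-(ArO)-2,3-dihydroxypropyl]-4-oxo-6-(2-phenylethyl)-4H-pyran-3-carbothioate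
Conditions: TFA/H2O (9:1), CH2Cl2, 0 °C
Reagents that add atoms: none
Why: Acid hydrolysis of the terminal isopropylidene acetal; the aryl ether at C8 (next to the electron-poor C8a) and the thioester should be stable to brief cold aqueous acid.

Step 10
Reactants: 16 S-ethyl 2-[(1S,2S)-1-(ArO)-2,3-dihydroxypropyl]-4-oxo-6-(2-phenylethyl)-4H-pyran-3-carbothioate
Product: 17 S-ethyl 2-[(1S,2S)-1-(ArO)-2,3-bis(triethylsilyloxy)propyl]-4-oxo-6-(2-phenylethyl)-4H-pyran-3-carbothioate
Conditions: Et3SiOTf, 2,6-lutidine, CH2Cl2, −78 °C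
Reagents that add atoms: triethylsilyl triflate, CC[Si](CC)(CC)OS(=O)(=O)C(F)(F)F
Why: Silyl ether formation with the silyl triflate and a hindered base is fast at −78 °C and masks both hydroxyls before they can acylate on the neighbouring thioester.

Step 11
Reactants: 17 S-ethyl 2-[(1S,2S)-1-(ArO)-2,3-bis(triethylsilyloxy)propyl]-4-oxo-6-(2-phenylethyl)-4H-pyran-3-carbothioate
Product: 18 S-ethyl 2-[(1S,2R)-1-(ArO)-3-oxo-2-(triethylsilyloxy)propyl]-4-oxo-6-(2-phenylethyl)-4H-pyran-3-carbothioate
Conditions: (COCl)2, DMSO, CH2Cl2, −78 to −40 °C; Et3N, −78 to −20 °C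
Reagents that add atoms: none
Why: Swern oxidation applied to a primary triethylsilyl ether: chlorodimethylsulfonium chloride attacks the unhindered primary silyl ether oxygen with loss of Et3SiCl and the alkoxysulfonium ylide collapses to the C6 aldehyde, while the secondary silyl ether stays.

Step 12
Reactants: 18 S-ethyl 2-[(1S,2R)-1-(ArO)-3-oxo-2-(triethylsilyloxy)propyl]-4-oxo-6-(2-phenylethyl)-4H-pyran-3-carbothioate
Product: 19 2-[(1S,2R)-1-(ArO)-3-oxo-2-(triethylsilyloxy)propyl]-4-oxo-6-(2-phenylethyl)-4H-pyran-3-carbaldehyde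
Conditions: Et3SiH, Pd/C (10% palladium on carbon), acetone, rt; filtered and used at once
Reagents that add atoms: none
Why: Fukuyama reduction: zerovalent palladium inserts into the C–S bond and Et3SiH delivers hydride to the acylpalladium, giving the C5 aldehyde under neutral conditions that should spare the C6 aldehyde, the silyl ether and both pyranone rings.

Step 13
Reactants: 19 2-[(1S,2R)-1-(ArO)-3-oxo-2-(triethylsilyloxy)propyl]-4-oxo-6-(2-phenylethyl)-4H-pyran-3-carbaldehyde
Product: 20 (5S,6R,7S,8S)-8-(ArO)-5,6-dihydroxy-2-(2-phenylethyl)-7-(triethylsilyloxy)-5,6,7,8-tetrahydro-4H-chromen-4-one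
Conditions: Cp2TiPh (3 equiv; from Cp2TiCl2, i-PrMgCl, then PhMgBr, THF, −78 °C to rt); 19 added slowly, THF (0.005 M), −78 to 0 °C; pH 7 buffer, air
Reagents that add atoms: none
Why: Two single-electron transfers from trivalent titanium turn the C5 and C6 formyl groups (the conjugated pyranone-3-carbaldehyde first) into titanoxy ketyl radicals, which couple to form the C5–C6 bond; the tetravalent titanium diolate is hydrolysed on work-up. The closest known reaction type is the intramolecular pinacol coupling of dials to trans-cycloalkane-1,2-diols with Cp2TiPh, together with the pinacol cyclisation of sugar-derived dialdehydes to cyclitols. The six-membered carbocycle (C4a, C5, C6, C7, C8, C8a) closes by radical–radical combination, formally a 6-exo-trig attack of the C5 ketyl on the C6 carbonyl. C6 is set by the C7 stereocentre: the new C6–O bond should form anti to the C7–OSiEt3 bond (dipole-minimised arrangement, as in pinacol cyclisations of α-alkoxy aldehydes), giving 6,7-trans; C5 is set by the reagent: the two bulky Cp2Ti(Ph)O groups cannot share one metal and stay on opposite faces, giving the 5,6-trans diol. The step needs chemoselective reduction of the two aldehydes beside two γ-pyrone carbonyls and the C8 aryl ether, which the mild reducing power of Cp2TiPh should secure, and ring closure over intermolecular coupling, which slow addition at high dilution should secure.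

Step 14
Reactants: 20 (5S,6R,7S,8S)-8-(ArO)-5,6-dihydroxy-2-(2-phenylethyl)-7-(triethylsilyloxy)-5,6,7,8-tetrahydro-4H-chromen-4-one
Product: 21 (5S,6R,7S,8S)-5,6,7-trihydroxy-8-(ArO)-2-(2-phenylethyl)-5,6,7,8-tetrahydro-4H-chromen-4-one (CNP0125425.2)
Conditions: HF·pyridine, pyridine, THF, 0 °C
Reagents that add atoms: none
Why: Fluoride-driven desilylation (Si–F bond formation) under buffered, non-solvolytic conditions, chosen because the C5 carbinol can ionise under protic acid (cation stabilised through O1).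

**Compound list**

1 | 2-methoxybenzene-1,4-diol | COc1cc(O)ccc1O | starting material
2 | 1-(2,5-dihydroxy-4-methoxyphenyl)ethanone | CC(=O)c1cc(O)c(OC)cc1O | intermediate
3 | 3-phenylpropanoyl chloride | O=C(Cl)CCc1ccccc1 | starting material
4 | 1-(2,5-dihydroxy-4-methoxyphenyl)-5-phenylpentane-1,3-dione (formed in the flask) | COc1cc(O)c(cc1O)C(=O)CC(=O)CCc1ccccc1 | intermediate
5 | 6-hydroxy-7-methoxy-2-(2-phenylethyl)-4H-chromen-4-one | COc1cc2oc(CCc3ccccc3)cc(=O)c2cc1O | intermediate
6 | but-3-yn-1-ylbenzene | C#CCCc1ccccc1 | starting material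
7 | 5-phenylpent-2-ynoic acid | OC(=O)C#CCCc1ccccc1 | intermediate
8 | 5-phenylpent-2-ynoyl chloride | ClC(=O)C#CCCc1ccccc1 | intermediate
9 | methyl 3,4-O-isopropylidene-L-threonate | COC(=O)[C@H](O)[C@@H]1COC(C)(C)O1 | starting material
10 | methyl (2S)-2-(ArO)-2-[(4S)-2,2-dimethyl-1,3-dioxolan-4-yl]acetate | COc1cc2oc(CCc3ccccc3)cc(=O)c2cc1O[C@H](C(=O)OC)[C@@H]1COC(C)(C)O1 | intermediate
11 | (2S)-2-(ArO)-2-[(4S)-2,2-dimethyl-1,3-dioxolan-4-yl]acetic acid | COc1cc2oc(CCc3ccccc3)cc(=O)c2cc1O[C@H](C(=O)O)[C@@H]1COC(C)(C)O1 | intermediate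
12 | 5-[(2S)-2-(ArO)-2-[(4S)-2,2-dimethyl-1,3-dioxolan-4-yl]-1-hydroxyethylidene]-2,2-dimethyl-1,3-dioxane-4,6-dione (acyl Meldrum's acid, enol form, formed in the flask) | COc1cc2oc(CCc3ccccc3)cc(=O)c2cc1O[C@H](C(O)=C1C(=O)OC(C)(C)OC1=O)[C@@H]1COC(C)(C)O1 | intermediate
13 | S-ethyl (4S)-4-(ArO)-4-[(4S)-2,2-dimethyl-1,3-dioxolan-4-yl]-3-oxobutanethioate | COc1cc2oc(CCc3ccccc3)cc(=O)c2cc1O[C@H](C(=O)CC(=O)SCC)[C@@H]1COC(C)(C)O1 | intermediate
14 | S-ethyl 2-{(2S)-2-(ArO)-2-[(4S)-2,2-dimethyl-1,3-dioxolan-4-yl]acetyl}-3-oxo-7-phenylhept-4-ynethioate (keto form drawn, enolised at the central carbon, formed in the flask) | COc1cc2oc(CCc3ccccc3)cc(=O)c2cc1O[C@H](C(=O)C(C(=O)SCC)C(=O)C#CCCc1ccccc1)[C@@H]1COC(C)(C)O1 | intermediate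
15 | S-ethyl 2-[(S)-(ArO)[(4S)-2,2-dimethyl-1,3-dioxolan-4-yl]methyl]-4-oxo-6-(2-phenylethyl)-4H-pyran-3-carbothioate | COc1cc2oc(CCc3ccccc3)cc(=O)c2cc1O[C@H](c1oc(CCc2ccccc2)cc(=O)c1C(=O)SCC)[C@@H]1COC(C)(C)O1 | intermediate
16 | S-ethyl 2-[(1S,2S)-1-(ArO)-2,3-dihydroxypropyl]-4-oxo-6-(2-phenylethyl)-4H-pyran-3-carbothioate | COc1cc2oc(CCc3ccccc3)cc(=O)c2cc1O[C@H](c1oc(CCc2ccccc2)cc(=O)c1C(=O)SCC)[C@@H](O)CO | intermediate
17 | S-ethyl 2-[(1S,2S)-1-(ArO)-2,3-bis(triethylsilyloxy)propyl]-4-oxo-6-(2-phenylethyl)-4H-pyran-3-carbothioate | COc1cc2oc(CCc3ccccc3)cc(=O)c2cc1O[C@H](c1oc(CCc2ccccc2)cc(=O)c1C(=O)SCC)[C@@H](O[Si](CC)(CC)CC)CO[Si](CC)(CC)CC | intermediate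
18 | S-ethyl 2-[(1S,2R)-1-(ArO)-3-oxo-2-(triethylsilyloxy)propyl]-4-oxo-6-(2-phenylethyl)-4H-pyran-3-carbothioate | COc1cc2oc(CCc3ccccc3)cc(=O)c2cc1O[C@H](c1oc(CCc2ccccc2)cc(=O)c1C(=O)SCC)[C@H](C=O)O[Si](CC)(CC)CC | intermediate
19 | 2-[(1S,2R)-1-(ArO)-3-oxo-2-(triethylsilyloxy)propyl]-4-oxo-6-(2-phenylethyl)-4H-pyran-3-carbaldehyde | COc1cc2oc(CCc3ccccc3)cc(=O)c2cc1O[C@H](c1oc(CCc2ccccc2)cc(=O)c1C=O)[C@H](C=O)O[Si](CC)(CC)CC | intermediate
20 | (5S,6R,7S,8S)-8-(ArO)-5,6-dihydroxy-2-(2-phenylethyl)-7-(triethylsilyloxy)-5,6,7,8-tetrahydro-4H-chromen-4-one | COc1cc2oc(CCc3ccccc3)cc(=O)c2cc1O[C@@H]1c2oc(CCc3ccccc3)cc(=O)c2[C@H](O)[C@@H](O)[C@@H]1O[Si](CC)(CC)CC | intermediate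
21 | (5S,6R,7S,8S)-5,6,7-trihydroxy-8-(ArO)-2-(2-phenylethyl)-5,6,7,8-tetrahydro-4H-chromen-4-one | COc1cc2oc(CCc3ccccc3)cc(=O)c2cc1O[C@@H]1c2oc(CCc3ccccc3)cc(=O)c2[C@H](O)[C@@H](O)[C@@H]1O | target

**Step count and risks**

Total step count: 14. Longest linear sequence: 12 steps (steps 1, 2 and 5 to 14, from 2-methoxybenzene-1,4-diol); 10 steps from the threonate 9.

Steps most likely to fail:

Step 13 (key step). What may go wrong: poor control of the C5/C6 configuration (closure to the cis-diol or to the other trans-diol), intermolecular coupling, or simple reduction of one aldehyde. Fallback, setting out from 19 and coming back at 20: 19 is cyclised with SmI2 and t-BuOH in THF at −78 °C, a samarium-bridged pinacol coupling that should give the 5,6-cis diol F1 with the C6 hydroxyl still anti to O7. The pyranone-bound C5 carbinol of F1 is then oxidised selectively with MnO2 in CH2Cl2 to the 6-hydroxy-5-ketone F2. Me4NBH(OAc)3 in MeCN/AcOH at −30 °C, bound to the C6 hydroxyl, should deliver hydride to the face of that hydroxyl and give the 5,6-trans diol 20.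

Step 8. What may go wrong: O-acylation in place of C-acylation, addition of chloride or pyridine to the ynoyl chloride, or 5-exo closure to a furanone. Fallback, setting out from 13 and coming back at 15: commercial methyl 3-oxo-5-phenylpentanoate is converted with HC(OMe)3 and H2SO4 (cat.) into methyl (2E)-3-methoxy-5-phenylpent-2-enoate F3, saponified with LiOH to (2E)-3-methoxy-5-phenylpent-2-enoic acid F4, and turned with (COCl)2 into (2E)-3-methoxy-5-phenylpent-2-enoyl chloride F5. Acylation of the magnesium enolate of 13 (MgCl2, pyridine) with this masked diketone gives the isolable C-acylated enol ether F6. p-TsOH (cat.) in toluene at 60 °C then closes the pyranone by addition–elimination with loss of methanol and gives 15.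

Step 11. What may go wrong: β-elimination of the aryloxide or epimerisation next to the new aldehyde under the amine base, or incomplete discrimination between the two silyl ethers. Fallback, setting out from 17 and coming back at 18: the primary silyl ether of 17 is cleaved selectively with HF·pyridine buffered with pyridine in THF at 0 °C to give the primary alcohol F7, which is oxidised base-free with Dess–Martin periodinane and NaHCO3 in CH2Cl2 to 18.

**Further compounds**

F1 | step 13 | (5R,6R,7S,8S)-8-(ArO)-5,6-dihydroxy-2-(2-phenylethyl)-7-(triethylsilyloxy)-5,6,7,8-tetrahydro-4H-chromen-4-one | COc1cc2oc(CCc3ccccc3)cc(=O)c2cc1O[C@@H]1c2oc(CCc3ccccc3)cc(=O)c2[C@@H](O)[C@@H](O)[C@@H]1O[Si](CC)(CC)CC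
F2 | step 13 | (6S,7S,8S)-8-(ArO)-6-hydroxy-2-(2-phenylethyl)-7-(triethylsilyloxy)-7,8-dihydro-4H-chromene-4,5(6H)-dione | COc1cc2oc(CCc3ccccc3)cc(=O)c2cc1O[C@@H]1c2oc(CCc3ccccc3)cc(=O)c2C(=O)[C@@H](O)[C@@H]1O[Si](CC)(CC)CC
F3 | step 8 | methyl (2E)-3-methoxy-5-phenylpent-2-enoate | CO/C(CCc1ccccc1)=C/C(=O)OC
F4 | step 8 | (2E)-3-methoxy-5-phenylpent-2-enoic acid | CO/C(CCc1ccccc1)=C/C(=O)O
F5 | step 8 | (2E)-3-methoxy-5-phenylpent-2-enoyl chloride | CO/C(CCc1ccccc1)=C/C(=O)Cl
F6 | step 8 | S-ethyl (4E)-2-{(2S)-2-(ArO)-2-[(4S)-2,2-dimethyl-1,3-dioxolan-4-yl]acetyl}-5-methoxy-3-oxo-7-phenylhept-4-enethioate | COc1cc2oc(CCc3ccccc3)cc(=O)c2cc1O[C@H](C(=O)C(C(=O)SCC)C(=O)/C=C(/OC)CCc1ccccc1)[C@@H]1COC(C)(C)O1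
F7 | step 11 | S-ethyl 2-[(1S,2S)-1-(ArO)-3-hydroxy-2-(triethylsilyloxy)propyl]-4-oxo-6-(2-phenylethyl)-4H-pyran-3-carbothioate | COc1cc2oc(CCc3ccccc3)cc(=O)c2cc1O[C@H](c1oc(CCc2ccccc2)cc(=O)c1C(=O)SCC)[C@@H](O[Si](CC)(CC)CC)CO
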